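**Retrosynthetic overview**

1. Ring numbering used throughout: C1 (C=O), C2 [C(OH)(cinnamoyl)], C3 (C=O), C4 [C(OMe)(prenyl)], C5 (enol C–OH), C6 (C-prenyl). Disconnecting C1–C2 and C3–C4 splits the ring into a four-carbon unit C4–C5–C6–C1 and a two-carbon unit C2–C3.
2. Enabling feature: C1 (a carbonyl carbon) and C4 (an sp3 carbon bearing OMe and prenyl) are the two ends of the vinylogous-acid unit C1(=O)–C6=C5(O)–C4, so they can be tied by the strained σ-bond of a squarate-derived cyclobutenone. C2(OH)–C3(=O) is an α-hydroxy-acid unit, supplied as the enolate of an acetonide-protected α,β-dihydroxy-γ-lactone whose β-carbon becomes the cinnamoyl carbonyl carbon.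
3. Key step: the lactone enolate adds to the cyclobutenone carbonyl (C1–C2), the alkoxide triggers 4π ring opening, and the dienolate closes onto the lactone carbonyl (C3–C4). The six-membered ring and both quaternary stereocentres form in one operation, controlled by one chiral-pool centre.
4. Ring order: cyclobutene ring (bought as the squarate), then the six-membered ring in the key step (hemiketal and acetonide rings are temporary). The side chain is finished by oxidation, olefination, acid unmasking and allylic oxidation, which also erases the controlling carbinol centre.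
5. The prenyl groups are carried as allyl groups through the Grignard steps and made by cross-metathesis before the key step.

Key step: step 5

Assumption: 2,3-O-isopropylidene-L-erythronolactone 7 is taken as a purchasable chiral-pool compound (the enantiomer of the common D-lactone); enolised compounds are drawn in the tautomer of the target SMILES.

Step 1
Reactants: 1 diisopropyl squarate
Product: 3 3-allyl-4-isopropoxycyclobut-3-ene-1,2-dione, via allyl carbinol adduct 2 (not isolated)
Conditions: CH2=CHCH2MgBr, THF, −78 °C; then 12 M aq HCl, 0 °C → rt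
Reagents that add atoms: allylmagnesium bromide, C=CC[Mg]Br; water, O
Why: Grignard 1,2-addition to one squarate carbonyl followed by acid-promoted transposition with loss of isopropanol is the standard entry to 3-alkyl-4-alkoxycyclobutenediones; no stereocentre remains.

Step 2
Reactants: 3 3-allyl-4-isopropoxycyclobut-3-ene-1,2-dione
Product: 4 (±)-4-hydroxy-3-isopropoxy-2,4-di(prop-2-enyl)cyclobut-2-en-1-one
Conditions: CH2=CHCH2MgBr, THF, −78 °C; H2O quench
Reagents that add atoms: allylmagnesium bromide, C=CC[Mg]Br
Why: Grignard 1,2-addition should occur at the carbonyl next to the alkoxy-bearing carbon, because the other carbonyl is deactivated as a vinylogous ester; the new centre is racemic, which is harmless because step 5 erases it.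

Step 3
Reactants: 4 (±)-4-hydroxy-3-isopropoxy-2,4-di(prop-2-enyl)cyclobut-2-en-1-one
Product: 5 (±)-3-isopropoxy-4-methoxy-2,4-di(prop-2-enyl)cyclobut-2-en-1-one
Conditions: MeI, Ag2O, MeCN, rt, dark
Reagents that add atoms: iodomethane, CI
Why: Purdie methylation etherifies the hindered tertiary alcohol without forming a free alkoxide, which would risk retro-addition or ring opening.

Step 4
Reactants: 5 (±)-3-isopropoxy-4-methoxy-2,4-di(prop-2-enyl)cyclobut-2-en-1-one
Product: 6 (±)-3-isopropoxy-4-methoxy-2,4-bis(3-methylbut-2-enyl)cyclobut-2-en-1-one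
Conditions: second-generation Grubbs catalyst RuCl2(=CHPh)(PCy3)(SIMes) (5 mol %), 2-methyl-2-butene/CH2Cl2, 40 °C
Reagents that add atoms: 2-methyl-2-butene, CC=C(C)C
Why: Olefin cross-metathesis converts both terminal allyl groups into prenyl groups while the tetrasubstituted ring alkene is inert; this avoids the allylic transposition a prenyl organometal would give in steps 1 and 2.

Step 5
Reactants: 6 (±)-3-isopropoxy-4-methoxy-2,4-bis(3-methylbut-2-enyl)cyclobut-2-en-1-one; 7 2,3-O-isopropylidene-L-erythronolactone
Product: 12 tricyclic lactol, via lithium enolate 8 (not isolated), via cyclobutenolate adduct 9 (not isolated), via ring-opened dienolate 10 (not isolated), via lithium lactolate 11 (not isolated)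
Conditions: 7, LiN(iPr)2, THF, −78 °C; add 6, −78 → −20 °C; AcOH, −78 °C
Reagents that add atoms: none
Why: Proposed new method: the lithium enolate 8 adds 1,2 to the strained carbonyl of 6 (future C1; C1–C2 bond) to give alkoxide 9, whose alkoxide-accelerated conrotatory 4π-electrocyclic opening (oxido and methoxy rotate outward) erases the racemic cyclobutenone centre and gives the single dienolate 10, and the γ-carbon of 10 adds to the lactone carbonyl (C3–C4 bond) to give lactolate 11, protonated to 12. The closest known reaction types are the aldol addition and alkylation of acetonide-protected α-hydroxy ester enolates, the alkoxide-accelerated ring opening of cyclobutenols in squarate-ester cascades and the addition of lithium enolates to γ-lactones to give lactols; their union into a formal [4+2] insertion of the C2–C3 unit into the acyl–C4 bond is new. The cyclohexenone ring closes by a 6-(enolendo)-exo-trig Claisen-type addition, and the five-membered hemiketal ring is the original lactone ring, kept cis-fused. C2 is set by the ring-fusion stereocentre of 7, because the two five-membered rings can only stay cis-fused and the electrophile enters on the face of the ring-fusion hydrogen; C4 is set by relay, since attack perpendicular to the planar lactone places the lactone ring carbon axial at C2 and the inward prenyl group of the dienolate terminus becomes axial at C4 on the same face, so prenyl and the future cinnamoyl carbon end up cis and methoxy and the C2 oxygen cis; the hemiketal carbon C3 follows from the cis ring fusion. The step needs 1,2- rather than 1,4-addition (hard lithium enolate, strained ketone), addition anti to the larger prenyl substituent on the sp3 ring carbon so that oxido and methoxy are trans and both rotate outward, and γ- rather than α-attack of the dienolate (only the γ-carbon gives an unstrained ring). Release of cyclobutene strain and the stability of the lithium lactolate should make the sequence irreversible.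

Step 6
Reactants: 12 tricyclic lactol
Product: 14 keto aldehyde, via open hydroxy ketone tautomer 13 (not isolated)
Conditions: Dess–Martin periodinane, pyridine, CH2Cl2, rt
Reagents that add atoms: none
Why: Dess–Martin oxidation acts on the primary alcohol of the open tautomer 13, which is in equilibrium with the hemiketal (whose tertiary hydroxyl cannot be oxidised), so the ring-chain equilibrium is drained to the aldehyde.

Step 7
Reactants: 14 keto aldehyde
Product: 15 (E)-styryl spiro-acetonide
Conditions: (EtO)2P(O)CH2Ph, NaN(SiMe3)2, THF, −78 → 0 °C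
Reagents that add atoms: diethyl benzylphosphonate, CCOP(=O)(Cc1ccccc1)OCC
Why: Horner–Wadsworth–Emmons olefination with the benzylphosphonate anion should give the (E)-styrene, and the aldehyde reacts much faster than the two hindered ketones, which have no α-hydrogen and cannot enolise.

Step 8
Reactants: 15 (E)-styryl spiro-acetonide
Product: 16 (2R,4S)-2,5-dihydroxy-2-[(1S,2E)-1-hydroxy-3-phenylprop-2-enyl]-4-methoxy-4,6-bis(3-methylbut-2-enyl)cyclohex-5-ene-1,3-dione
Conditions: 2 M aq HCl, THF, rt
Reagents that add atoms: water, O
Why: Acid hydrolysis cleaves the acetonide and, by addition–elimination at C5, the isopropyl vinylogous ester; C2 and C4 are quaternary and cannot epimerise, and ionisation of the allylic carbinol is disfavoured by the adjacent electron-poor quaternary carbon.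

Step 9
Reactants: 16 (2R,4S)-2,5-dihydroxy-2-[(1S,2E)-1-hydroxy-3-phenylprop-2-enyl]-4-methoxy-4,6-bis(3-methylbut-2-enyl)cyclohex-5-ene-1,3-dione
Product: 17 microfolian
Conditions: MnO2 (activated, excess), CH2Cl2, rt
Reagents that add atoms: none
Why: MnO2 allylic oxidation should convert only the styryl carbinol into the enone, which erases the stereocentre that relayed the chirality and leaves the tertiary C2 hydroxyl, the enol and the prenyl alkenes untouched.

**Compound list**

1 | diisopropyl squarate (3,4-diisopropoxycyclobut-3-ene-1,2-dione) | CC(C)OC1=C(OC(C)C)C(=O)C1=O | starting material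
2 | (±)-4-hydroxy-2,3-diisopropoxy-4-(prop-2-enyl)cyclobut-2-en-1-one (allyl carbinol adduct, not isolated) | C=CCC1(O)C(OC(C)C)=C(OC(C)C)C1=O | intermediate
3 | 3-allyl-4-isopropoxycyclobut-3-ene-1,2-dione | C=CCC1=C(OC(C)C)C(=O)C1=O | intermediate
4 | (±)-4-hydroxy-3-isopropoxy-2,4-di(prop-2-enyl)cyclobut-2-en-1-one | C=CCC1=C(OC(C)C)C(O)(CC=C)C1=O | intermediate
5 | (±)-3-isopropoxy-4-methoxy-2,4-di(prop-2-enyl)cyclobut-2-en-1-one | C=CCC1=C(OC(C)C)C(OC)(CC=C)C1=O | intermediate
6 | (±)-3-isopropoxy-4-methoxy-2,4-bis(3-methylbut-2-enyl)cyclobut-2-en-1-one | CC(C)=CCC1=C(OC(C)C)C(OC)(CC=C(C)C)C1=O | intermediate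
7 | 2,3-O-isopropylidene-L-erythronolactone, (3aS,6aS)-2,2-dimethyldihydrofuro[3,4-d][1,3]dioxol-4(3aH)-one | O=C1[C@H]2OC(C)(C)O[C@H]2CO1 | starting material
8 | lithium enolate of 7 (not isolated) | [Li+].[O-]C1=C2OC(C)(C)O[C@H]2CO1 | intermediate
9 | lithium cyclobutenolate 1,2-adduct of 8 to 6 (not isolated; lactone unit cis to OMe, both enantiomers of 6 react, cyclobutene centres not specified) | [Li+].[O-]C1(C(CC=C(C)C)=C(OC(C)C)C1(OC)CC=C(C)C)[C@]23OC(C)(C)O[C@H]2COC3=O | intermediate
10 | ring-opened lithium dienolate (not isolated; lactone unit and the prenyl group of the methoxy-bearing terminus both inward) | [Li+].[O-]/C([C@]12OC(C)(C)O[C@H]1COC2=O)=C(CC=C(C)C)/C(OC(C)C)=C(OC)\CC=C(C)C | intermediate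
11 | lithium lactolate, lithium salt of 12 (not isolated) | [Li+].CO[C@]1(CC=C(C)C)[C@@]2([O-])OC[C@@H]3OC(C)(C)O[C@]23C(=O)C(CC=C(C)C)=C1OC(C)C | intermediate
12 | tricyclic lactol: cyclohexenone ring (C1=O, C4 with OMe and prenyl, C5 OiPr, C6 prenyl) cis-fused at C2–C3 to a 2-hydroxyoxolane (hemiketal at C3), which is cis-fused at C2–CH to the acetonide; C2 and C4 configured as in 17 | CO[C@]1(CC=C(C)C)[C@@]2(O)OC[C@@H]3OC(C)(C)O[C@]23C(=O)C(CC=C(C)C)=C1OC(C)C | intermediate
13 | open hydroxy ketone tautomer of 12 (not isolated): spiro-acetonide at C2 carrying CH2OH, free C3 ketone | CO[C@]1(CC=C(C)C)C(=O)[C@]2(OC(C)(C)O[C@H]2CO)C(=O)C(CC=C(C)C)=C1OC(C)C | intermediate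
14 | keto aldehyde: spiro-acetonide at C2 carrying a formyl group on the acetonide CH; C2 and C4 as in 17 | CO[C@]1(CC=C(C)C)C(=O)[C@]2(OC(C)(C)O[C@H]2C=O)C(=O)C(CC=C(C)C)=C1OC(C)C | intermediate
15 | (E)-styryl spiro-acetonide: 2-O,1′-O-isopropylidene derivative of 16 with the C5 hydroxyl as isopropyl ether | CO[C@]1(CC=C(C)C)C(=O)[C@]2(OC(C)(C)O[C@H]2/C=C/c3ccccc3)C(=O)C(CC=C(C)C)=C1OC(C)C | intermediate
16 | (2R,4S)-2,5-dihydroxy-2-[(1S,2E)-1-hydroxy-3-phenylprop-2-enyl]-4-methoxy-4,6-bis(3-methylbut-2-enyl)cyclohex-5-ene-1,3-dione | CO[C@]1(CC=C(C)C)C(=O)[C@@](O)([C@@H](O)/C=C/c2ccccc2)C(=O)C(CC=C(C)C)=C1O | intermediate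
17 | microfolian, (2R,4S)-2,5-dihydroxy-4-methoxy-4,6-bis(3-methylbut-2-enyl)-2-[(2E)-3-phenylprop-2-enoyl]cyclohex-5-ene-1,3-dione | CO[C@]1(CC=C(C)C)C(=O)[C@@](O)(C(=O)/C=C/c2ccccc2)C(=O)C(CC=C(C)C)=C1O | target

**Step count and risks**

Total step count: 9. Longest linear sequence: 9 steps (1 → 17); lactone 7 enters as purchased at step 5.

The three steps most likely to fail:

1. Step 5 (proposed new method). The aldolate may revert by retro-aldol, or the lactone enolate may undergo β-elimination, before the ring opens. The closure joins two fully substituted carbons beside a third and may be too slow, so that the dienolate is only protonated. Any loss of geometric purity of the dienolate would erode the configuration at C4. Fallback with known reaction types, setting out from 6 and returning at 12: 6 is heated in toluene with pentafluorophenol and Et3N, so that thermal ring opening gives the vinylketene, which is trapped as pentafluorophenyl (3Z)-3-isopropoxy-4-methoxy-7-methyl-2-(3-methylbut-2-enyl)octa-3,6-dienoate F1 (excess phenol so that trapping outruns the intramolecular ketene–alkene cycloaddition). C-acylation of lithium enolate 8 (from 7) with this active ester at −78 °C should give the β-keto lactone F2 (C1–C2 bond, same face control). LiN(SiMe3)2 then deprotonates C6, and the dienolate closes onto the lactone carbonyl by an intramolecular Claisen-type addition (C3–C4 bond) to give lactol 12.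

2. Step 8. Hydrolysis of the hindered isopropyl enol ether may be slow, and under stronger acid a prenyl group can cyclise onto the enol oxygen and the allylic carbinol can ionise. Fallback, setting out from 15 and returning at 17: 80% aq AcOH at 40 °C removes only the acetonide to give the diol isopropyl enol ether F5. MnO2 then oxidises the allylic carbinol to O-isopropyl microfolian F6. BCl3 in CH2Cl2 at −78 °C finally cleaves the O–isopropyl bond by Lewis-acid dealkylation instead of hydrolysis and gives 17.

3. Step 6. The hemiketal may be so favoured that the primary alcohol is hardly available, the oxidation stalls, and the oxidant attacks the enol ether or the alkenes instead. Fallback, setting out from 12 and returning at 15: a Mitsunobu reaction with 1-phenyl-1H-tetrazole-5-thiol (PPh3, DIAD) traps the open tautomer as the tetrazolyl sulfide F3. (NH4)6Mo7O24·4H2O/H2O2 in EtOH oxidises it to the tetrazolyl sulfone F4. Julia–Kocienski olefination with benzaldehyde (KN(SiMe3)2, DME, −60 °C) should then give the (E)-styrene 15.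

**Further compounds**

F1 | step 5 | pentafluorophenyl (3Z)-3-isopropoxy-4-methoxy-7-methyl-2-(3-methylbut-2-enyl)octa-3,6-dienoate (racemic) | O=C(Oc1c(F)c(F)c(F)c(F)c1F)C(CC=C(C)C)/C(OC(C)C)=C(OC)\CC=C(C)C
F2 | step 5 | β-keto lactone (ketone form of dienolate 10; C-acylated 7) | O=C(C(CC=C(C)C)/C(OC(C)C)=C(OC)\CC=C(C)C)[C@]12OC(C)(C)O[C@H]1COC2=O
F3 | step 6 | 1-phenyl-1H-tetrazol-5-yl sulfide of open tautomer 13 | CO[C@]1(CC=C(C)C)C(=O)[C@]2(OC(C)(C)O[C@H]2CSc3nnnn3-c4ccccc4)C(=O)C(CC=C(C)C)=C1OC(C)C
F4 | step 6 | 1-phenyl-1H-tetrazol-5-yl sulfone | CO[C@]1(CC=C(C)C)C(=O)[C@]2(OC(C)(C)O[C@H]2CS(=O)(=O)c3nnnn3-c4ccccc4)C(=O)C(CC=C(C)C)=C1OC(C)C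
F5 | step 8 | diol isopropyl enol ether (16 with the C5 hydroxyl as isopropyl ether) | CO[C@]1(CC=C(C)C)C(=O)[C@@](O)([C@@H](O)/C=C/c2ccccc2)C(=O)C(CC=C(C)C)=C1OC(C)C
F6 | step 8 | O-isopropyl microfolian (17 with the C5 hydroxyl as isopropyl ether) | CO[C@]1(CC=C(C)C)C(=O)[C@@](O)(C(=O)/C=C/c2ccccc2)C(=O)C(CC=C(C)C)=C1OC(C)C
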